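Start with the solid. E dissolves to Q, and Q goes on through L and G to Z.

E 0.010 M; time 30 min

    Q ⇌ L (K1 = 0.17, k1 = 0.034 s⁻¹)
    L ⇌ G (K2 = 0.60, k2 = 7.1 × 10⁻⁴ s⁻¹)
    G ⇌ Z (K3 = 0.71, k3 = 0.0067 s⁻¹)
    E ⇌ Q, rate k4*(cs4 - [Q]) while solid is left; crystals form when [Q] > cs4 (cs4 = 1.1 mM, k4 = 0.029 s⁻¹)

- solid, in amounts per volume of the solution: E
- at the start none of E is in solution
- what has only dissolved of E counts as not reacted
- the reaction counts as stopped when no species that holds the E changes by six tenths of a point or more over the second half of the time
- run time (flask): 30 min

* the state of affairs at 30 min: stopped, and by what, or still going (for what has run out or reacted, a solid counts together with what of it has only dissolved) (it is still moving / forward and back rates have come level / all of E has reacted)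
* part of the E that has turned into other species by 30 min (what has only dissolved does not count)
* how much L there is at 30 min, in percent of the E charged

Two numbers here don't seem to go together. Q passes to L with a forward half-life of 0.340 min, so the run holds about 88.3 such half-lives, and yet my reckoning below keeps the conversion well short of the charge.

The first step runs back as well, and it comes level quickly (a pre-equilibrium). So reckon in fractions of the charge, while solid is left:

Q at its solubility: 11.0 %

L, the equilibrium constant 0.17 times that: 1.87 %

Call this the standing share of L, the fraction of the charge that L holds beside undissolved solid. G and Z add their own equilibrium shares on top:

ceiling of conversion: 3.79 %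

That leaves 85.2 % of the charge as solid at rest, so solid is left.

Now replace the curve of L by its flat level for the whole run. Its forward flow into G would carry 2.39 %, more than the 1.92 % that G and Z hold at rest. That flow errs by leaving out the way back. G and Z relax with each other faster than L does with G, so count them as one pool, which nears its rest level with this time constant:

pool time constant: 24.1 min

conversion I commit to at the asked time: 3.24 %

gain of the pool over the second half: 0.48 percentage points

That gain, shared by G and Z, falls under the stopping mark, so I commit to level rates with L at the standing share.

The forecast reads forward and back rates have come level, conv 3.2 % and y_P 1.87 %, on the ground that “solid stays in excess”.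

The flask gives forward and back rates have come level, conv 3.19 % and y_P 1.87 %.

L in this flask stands at 1.87 %, the standing share of 1.87 %. The main reason for the small conversion is the undoing of L into Q: the run without it converts 100 % of E, against 3.19 % with it. Now take a neighbour flask charged with 0.0025 M of E, the time held. Its standing share is 7.48 %, and that neighbour flask holds L at 7.46 %.

The constants stand for no real mixture, and the outcome is calculated.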